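**Plan**

- Cuts, last to first: the three allyl esters; the ester joining the C2' carboxyl of the isocitrate on unit A to the C4α-CH2OH of unit B; both C11–O ether bonds (aldehyde plus silylated α-hydroxy ester); each isocitrate at C2'–CH2 (malate alkylation); unit A at C8–C9 and C5–C10; unit B at C4–C5 and C9–C10.
- Enabling feature: in ring B of unit A, C5 and C8 are 1,4-related through C6–C7, and the C9–C10 edge carries an oxidisable carbon (C11) on C9 and the angular methyl on C10. Ring B is therefore the adduct of a C5=C6–C7=C8 diene and an (E)-3-methyl-enoyl dienophile C9=C10; since C10 and C5 are also linked through C1–C2–C3–C4(Me2), one intramolecular Diels–Alder reaction of an acyclic triene closes ring A and ring B together.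
- Unit A, forward: nitrile alkylation (quaternary C4) → Takai olefination → enoate → Suzuki diene carrying CH2SPh as the masked C12 methylidene → oxazolidinone imide → cycloaddition (both rings) → auxiliary off, C6=C7 reduced, sulfoxide elimination → albicanol → aldehyde.
- Unit B, forward: farnesyl acetate → allylic oxidation → asymmetric epoxidation → radical bicyclisation with trivalent titanium (ring A, then ring B, exocyclic alkene) → C3 deoxygenation → C11 aldehyde.
- Assembly: each C11 aldehyde is joined to a (1R,2S)-isocitrate triester made from (R)-malic acid, the halves are esterified, and the allyl esters are removed with zerovalent palladium.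
- Stereochemistry: C9/C10 of unit A from the (E)-enoyl geometry and the (S)-benzyl oxazolidinone, C5 from the endo transition state; C4, C5, C9, C10 of unit B from the epoxide and chair folding; C1' from (R)-malate, C2' from anti alkylation of its dianion.

Key step: step 9

Remark: positions use drimane numbering (C11 = CH2O carbon on C9, C12 = methylidene carbon on C8, the oxygenated C4 substituent of unit B is called C4α-CH2O), C1'/C2' are the O-bearing and the adjacent carbon of each isocitrate, and compounds 10, 24 and 36 are assumed to be purchasable.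

**Unit A (steps 1–13)**

Step 1
Reactants: 1 isobutyronitrile; 2 2-(3-chloropropyl)-2-methyl-1,3-dioxolane
Product: 3 2,2-dimethyl-5-(2-methyl-1,3-dioxolan-2-yl)pentanenitrile
Conditions: LiN(iPr)2, THF, −78 °C; then 2, DMPU, −78 °C → rt
Reagents that add atoms: none
Why: SN2 alkylation of the lithiated nitrile at the primary chloride should install the quaternary C4 with its gem-dimethyl group and the C1–C3 chain in one operation, with no stereocentre formed.

Step 2
Reactants: 3
Product: 5 2,2-dimethyl-6-oxoheptanal, via ketal aldehyde 4 (not isolated)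
Conditions: iBu2AlH, CH2Cl2, −78 °C; then 1 M aq. HCl, THF, 0 °C → rt
Reagents that add atoms: water, O
Why: Nitrile-to-aldehyde reduction stops at the aluminium imine, and the acidic work-up should hydrolyse imine and dioxolane together, the aldehyde being unable to enolise because it has no α-hydrogen.

Step 3
Reactants: 5; 6 iodoform
Product: 7 (E)-8-iodo-6,6-dimethyloct-7-en-2-one
Conditions: CrCl2, THF/dioxane, 0 °C → rt
Reagents that add atoms: none
Why: Takai olefination with the geminal dichromium reagent formed from CHI3 and divalent chromium should convert the aldehyde, not the ketone, into the (E)-alkenyl iodide.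

Step 4
Reactants: 7; 8 triethyl phosphonoacetate
Product: 9 ethyl (2E,8E)-9-iodo-3,7,7-trimethylnona-2,8-dienoate
Conditions: NaH, THF, 0 → 65 °C; the (2Z) isomer is removed by chromatography
Reagents that add atoms: none
Why: Horner–Wadsworth–Emmons olefination of the methyl ketone should favour the (E)-enoate (ester trans to the longer chain), the geometry that later places C11 and the C10 methyl cis.

Step 5
Reactants: 10 (E)-2-(3-chloroprop-1-en-1-yl)-4,4,5,5-tetramethyl-1,3,2-dioxaborolane; 11 thiophenol
Product: 12 (E)-4,4,5,5-tetramethyl-2-[3-(phenylsulfanyl)prop-1-en-1-yl]-1,3,2-dioxaborolane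
Conditions: K2CO3, DMF, 0 °C → rt
Reagents that add atoms: none
Why: SN2 displacement of the allylic chloride by thiophenolate should give the sulfide and leave the (E)-alkenyl boronate untouched.

Step 6
Reactants: 9; 12
Product: 13 ethyl (2E,8E,10E)-3,7,7-trimethyl-12-(phenylsulfanyl)dodeca-2,8,10-trienoate
Conditions: Pd(dppf)Cl2 (5 mol %), aq. K3PO4, THF, 40 °C
Reagents that add atoms: none
Why: Suzuki–Miyaura coupling of the (E)-alkenyl iodide with the (E)-alkenyl boronate proceeds with retention at both partners and should give the (E,E)-diene.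

Step 7
Reactants: 13
Product: 14 (2E,8E,10E)-3,7,7-trimethyl-12-(phenylsulfanyl)dodeca-2,8,10-trienoic acid
Conditions: LiOH, THF/MeOH/H2O, 50 °C; then dilute HCl
Reagents that add atoms: lithium hydroxide, [Li+].[OH-]
Why: Saponification of the ethyl ester should give the acid without moving the trisubstituted double bond.

Step 8
Reactants: 14; 15 (S)-4-benzyl-1,3-oxazolidin-2-one
Product: 17 (S)-4-benzyl-3-[(2E,8E,10E)-3,7,7-trimethyl-12-(phenylsulfanyl)dodeca-2,8,10-trienoyl]-1,3-oxazolidin-2-one, via mixed pivalic anhydride 16 (not isolated)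
Conditions: t-BuCOCl, Et3N, THF, −20 °C; then LiCl, 15, −20 °C → rt
Reagents that add atoms: none
Why: N-Acylation through the mixed anhydride (attack at the less hindered enoyl carbonyl) attaches the chiral auxiliary that activates the dienophile and controls its face.

Step 9
Reactants: 17
Product: 18 (4S)-4-benzyl-3-{[(1S,2S,4aS,8aS)-5,5,8a-trimethyl-2-[(phenylsulfanyl)methyl]-1,2,4a,5,6,7,8,8a-octahydronaphthalen-1-yl]carbonyl}-1,3-oxazolidin-2-one (trans-fused, C6=C7, 8β-CH2SPh)
Conditions: Me2AlCl (1.5 equiv), CH2Cl2, −30 → 0 °C; aq. HCl quench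
Reagents that add atoms: none
Why: Me2AlCl should bind both imide carbonyls as a cationic chelate that locks the enoyl unit s-cis and lowers its LUMO, and the tethered (E,E)-diene then adds in a concerted, asynchronous intramolecular [4+2] cycloaddition that makes C8–C9 and C5–C10 together. The closest known reaction type is the Lewis-acid-promoted intramolecular Diels–Alder reaction of deca-2,8,10-trienoyl oxazolidinones (type 1, tether on the diene terminus). Ring B closes as the new cyclohexene by suprafacial addition on both partners, and ring A closes in the same event as the six-membered carbocycle that the C1–C4 tether spans across the new C5–C10 bond, the tether folding chair-like. C9 and C10 are fixed relative to each other by the (E) geometry of the enoyl unit (C10 methyl cis to the acyl carbon, so C11 and the C10 methyl end cis on ring B) and in the absolute sense by the benzyl group of the auxiliary, which covers the Re face of C9 in the chelate so that the diene adds to the Si face. C5 is set by the endo orientation of the chelated carbonyl under the diene, which puts H-5 anti to the C10 methyl (trans ring fusion), and C8 (CH2SPh cis to C11) follows from the (E)-C7=C8 bond and is erased in step 12. The step needs endo over exo selectivity and enough reactivity at a trisubstituted dienophile; the chelate activation, the strong endo preference of chelated enoyl dienophiles and the gem-dimethyl group at C4 that favours the folded conformer are what should secure this.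

Step 10
Reactants: 18
Product: 19 {(1S,2S,4aS,8aS)-5,5,8a-trimethyl-2-[(phenylsulfanyl)methyl]-1,2,4a,5,6,7,8,8a-octahydronaphthalen-1-yl}methanol
Conditions: LiBH4, H2O (1 equiv), Et2O, 0 °C
Reagents that add atoms: none
Why: Reductive cleavage of the N-acyl oxazolidinone (hydride attack at the exocyclic carbonyl) should give the C11 alcohol and return the auxiliary without change at C9.

Step 11
Reactants: 19
Product: 20 {(1S,2S,4aS,8aS)-5,5,8a-trimethyl-2-[(phenylsulfanyl)methyl]decahydronaphthalen-1-yl}methanol
Conditions: TsNHNH2, NaOAc, DME/H2O, 85 °C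
Reagents that add atoms: none
Why: Diimide reduction transfers H2 in a concerted syn fashion to the only C=C bond (C6=C7) and tolerates the sulfide, which would poison a heterogeneous catalyst.

Step 12
Reactants: 20
Product: 22 albicanol [(1S,4aS,8aS)-5,5,8a-trimethyl-2-methylidenedecahydronaphthalen-1-yl]methanol, via sulfoxide 21 (not isolated)
Conditions: m-CPBA (1.0 equiv), CH2Cl2, −78 °C; then NaHCO3, toluene, 110 °C
Reagents that add atoms: none
Why: S-Oxidation followed by thermal syn elimination of benzenesulfenic acid (sulfoxide pyrolysis) can only take the single β-hydrogen at C8 and should therefore give the exocyclic C8=C12 alkene and remove the C8 stereocentre.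

Step 13
Reactants: 22
Product: 23 albicanal, (1S,4aS,8aS)-5,5,8a-trimethyl-2-methylidenedecahydronaphthalene-1-carbaldehyde
Conditions: Dess–Martin periodinane, NaHCO3, CH2Cl2, 0 °C; used at once
Reagents that add atoms: none
Why: Dess–Martin oxidation under buffered, non-enolising conditions should give the β,γ-unsaturated aldehyde without epimerisation at C9 or migration of the double bond.

**Isocitrate building blocks (steps 14–18)**

Step 14
Reactants: 24 (R)-malic acid
Product: 26 (3R)-3-hydroxy-4-methoxy-4-oxobutanoic acid, via O-trifluoroacetyl malic anhydride 25 (not isolated)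
Conditions: (CF3CO)2O, 0 °C → rt, then evaporation; MeOH, rt
Reagents that add atoms: methanol, CO
Why: The O-acylated cyclic anhydride should be opened by methanol at the more electrophilic carbonyl next to the acyloxy carbon (regioselective anhydride opening) with loss of the trifluoroacetate, the stereocentre staying untouched.

Step 15
Reactants: 26; 27 2-(trimethylsilyl)ethanol
Product: 28 1-methyl 4-[2-(trimethylsilyl)ethyl] (2R)-2-hydroxybutanedioate
Conditions: DCC, DMAP (cat.), CH2Cl2, 0 °C → rt
Reagents that add atoms: none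
Why: Steglich esterification of the free carboxyl with the primary silyl alcohol, which outcompetes the hindered secondary hydroxyl, installs a fluoride-labile ester at the future C2' carboxyl.

Step 16
Reactants: 28; 29 allyl bromoacetate
Product: 30 1-methyl 3-(prop-2-en-1-yl) 2-[2-(trimethylsilyl)ethyl] (1R,2S)-1-hydroxypropane-1,2,3-tricarboxylate
Conditions: LiN(iPr)2 (2.2 equiv), THF, −78 → −20 °C; then 29, −78 → −20 °C; AcOH quench
Reagents that add atoms: none
Why: Fráter–Seebach alkylation of the alkoxide-enolate dianion occurs anti to the alkoxide oxygen within the lithium chelate, which should set C2' as S and give the (1R,2S)-isocitrate pattern with three different esters.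

Step 17
Reactants: 26
Product: 31 1-methyl 4-(prop-2-en-1-yl) (2R)-2-hydroxybutanedioate
Conditions: allyl bromide, KHCO3, DMF, rt
Reagents that add atoms: allyl bromide, C=CCBr
Why: Carboxylate alkylation (SN2) under weakly basic conditions should esterify only the acid.

Step 18
Reactants: 31; 29 allyl bromoacetate
Product: 32 1-methyl 2,3-di(prop-2-en-1-yl) (1R,2S)-1-hydroxypropane-1,2,3-tricarboxylate
Conditions: LiN(iPr)2 (2.2 equiv), THF, −78 → −20 °C; then 29, −78 → −20 °C; AcOH quench
Reagents that add atoms: none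
Why: The same Fráter–Seebach anti alkylation should set C2' as S, the allyl ester enolate being kept cold so that it does not rearrange.

**Ether of unit A (steps 19–20)**

Step 19
Reactants: 23; 30
Product: 34 albicanyl ether of 30 (unit A ether triester), via trimethylsilyl ether 33 (not isolated)
Conditions: 30, (Me3Si)2NH, Me3SiOTf (1 mol %), CH2Cl2, rt, then evaporation; 23, Et3SiH, Me3SiOTf (0.2 equiv), CH2Cl2, −78 → −40 °C
Reagents that add atoms: none
Why: In this reductive etherification the silyl ether adds to the activated aldehyde to give an oxocarbenium ion that Et3SiH reduces, so the C11–O bond forms under non-basic conditions without breaking a bond at C1', C2' or C9.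

Step 20
Reactants: 34
Product: 35 unit A ether acid (C2' carboxyl free, methyl ester at C1', allyl ester on the CH2 carboxyl)
Conditions: Bu4NF, THF, 0 °C; dilute HCl work-up
Reagents that add atoms: none
Why: Fluoride attack at silicon triggers fragmentation of the 2-(trimethylsilyl)ethyl ester with loss of ethene and should free only the C2' carboxyl, the short cold exposure being meant to avoid β-elimination of the ether oxygen.

**Unit B (steps 21–30)**

Step 21
Reactants: 36 (2E,6E)-farnesyl acetate
Product: 37 (2E,6E,10E)-12-hydroxy-3,7,11-trimethyldodeca-2,6,10-trien-1-yl acetate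
Conditions: SeO2 (cat.), t-BuOOH, salicylic acid (cat.), CH2Cl2, rt
Reagents that add atoms: tert-butyl hydroperoxide, CC(C)(C)OO
Why: Allylic oxidation with SeO2 (ene reaction, then [2,3]-shift) is selective for the (E)-methyl group of the terminal trisubstituted alkene and should give the (E)-allylic alcohol.

Step 22
Reactants: 37
Product: 38 (2E,6E)-9-[(2S,3S)-3-(hydroxymethyl)-3-methyloxiran-2-yl]-3,7-dimethylnona-2,6-dien-1-yl acetate
Conditions: Ti(OiPr)4 (cat.), L-(+)-diethyl tartrate (cat.), t-BuOOH, 4 Å molecular sieves, CH2Cl2, −20 °C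
Reagents that add atoms: tert-butyl hydroperoxide, CC(C)(C)OO
Why: Sharpless asymmetric epoxidation acts only on the allylic alcohol alkene, and L-(+)-diethyl tartrate should deliver oxygen to the face that gives the (2S,3S)-epoxide.

Step 23
Reactants: 38
Product: 39 tert-butyldiphenylsilyl ether of 38
Conditions: t-BuPh2SiCl, imidazole, DMF, rt
Reagents that add atoms: tert-butyl(chloro)diphenylsilane, CC(C)(C)[Si](Cl)(c1ccccc1)c1ccccc1
Why: Silylation of the primary alcohol gives a robust ether that marks the future C4α-CH2O group.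

Step 24
Reactants: 39
Product: 40 {(1S,4aR,5R,6S,8aS)-5-{[tert-butyl(diphenyl)silyl]oxymethyl}-6-hydroxy-5,8a-dimethyl-2-methylidenedecahydronaphthalen-1-yl}methyl acetate (3β-OH, trans-fused)
Conditions: Cp2TiCl2 (2.2 equiv), Mn dust, THF, rt; dilute HCl work-up
Reagents that add atoms: none
Why: Cp2TiCl (trivalent titanium) opens the epoxide homolytically to the tertiary radical, which should close ring A and then ring B by two 6-endo cyclisations through a chair–chair fold and end by β-hydrogen loss to the exocyclic alkene (epoxy-polyene radical cyclisation); the epoxide CH carbon (C3) fixes the absolute sense of C5, C9 and C10, and the bulkier CH2OSi group on the planar C4 radical should take the equatorial (α) position.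

Step 25
Reactants: 40
Product: 41 O-(imidazol-1-ylthiocarbonyl) derivative of 40 at C3
Conditions: 1,1'-thiocarbonyldiimidazole, DMAP, ClCH2CH2Cl, 70 °C
Reagents that add atoms: 1,1'-thiocarbonyldiimidazole, S=C(n1ccnc1)n1ccnc1
Why: Thioacylation of the hindered equatorial C3 alcohol gives the thiocarbonyl derivative needed for radical deoxygenation.

Step 26
Reactants: 41
Product: 42 {(1S,4aR,5R,8aS)-5-{[tert-butyl(diphenyl)silyl]oxymethyl}-5,8a-dimethyl-2-methylidenedecahydronaphthalen-1-yl}methyl acetate
Conditions: Bu3SnH, AIBN, toluene, 110 °C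
Reagents that add atoms: none
Why: In this Barton–McCombie deoxygenation the stannyl radical adds to sulfur, the C3–O bond fragments and the secondary radical is reduced by Bu3SnH, which removes the helper oxygen.

Step 27
Reactants: 42
Product: 43 {(1S,4aR,5R,8aS)-5-{[tert-butyl(diphenyl)silyl]oxymethyl}-5,8a-dimethyl-2-methylidenedecahydronaphthalen-1-yl}methanol
Conditions: K2CO3 (cat.), MeOH, rt
Reagents that add atoms: none
Why: Base-catalysed transesterification should remove the acetate and leave the silyl ether.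

Step 28
Reactants: 43
Product: 44 (1S,4aR,5R,8aS)-5-{[tert-butyl(diphenyl)silyl]oxymethyl}-5,8a-dimethyl-2-methylidenedecahydronaphthalene-1-carbaldehyde
Conditions: Dess–Martin periodinane, NaHCO3, CH2Cl2, 0 °C; used at once
Reagents that add atoms: none
Why: Dess–Martin oxidation under buffered conditions should give the aldehyde without epimerisation at C9 or alkene migration.

Step 29
Reactants: 44; 32
Product: 46 silyl-protected unit B ether triester, via trimethylsilyl ether 45 (not isolated)
Conditions: 32, (Me3Si)2NH, Me3SiOTf (1 mol %), CH2Cl2, rt, then evaporation; 44, Et3SiH, Me3SiOTf (0.2 equiv), CH2Cl2, −78 → −40 °C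
Reagents that add atoms: none
Why: The same reductive etherification (oxocarbenium formation, then hydride transfer from Et3SiH) should form the C11–O bond of unit B without touching any stereocentre or the hindered silyl ether.

Step 30
Reactants: 46
Product: 47 unit B ether triester with free C4α-CH2OH
Conditions: HF·pyridine, excess pyridine, THF, 0 °C → rt
Reagents that add atoms: none
Why: Buffered fluoride desilylation should free the neopentyl alcohol without β-elimination in the ether triester and without adding HF to the exocyclic alkene.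

**Coupling and deprotection (steps 31–32)**

Step 31
Reactants: 35; 47
Product: 49 tris-allyl ester of the target, via mixed trichlorobenzoic anhydride 48 (not isolated)
Conditions: 2,4,6-Cl3C6H2COCl, Et3N, THF, 0 °C; then 47, DMAP, toluene, rt
Reagents that add atoms: none
Why: Yamaguchi esterification through the mixed aromatic anhydride and an acyl-pyridinium intermediate should join the hindered acid and the neopentyl alcohol, with short cold activation meant to avoid enolisation at C2'.

Step 32
Reactants: 49
Product: 50 target CNP0420141.2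
Conditions: Pd(PPh3)4 (10 mol %), morpholine, THF, rt; dilute acid work-up
Reagents that add atoms: none
Why: Zerovalent palladium ionises the three allyl esters to π-allyl complexes that morpholine traps (allyl transfer), which should free the three carboxylic acids under neutral conditions that leave the methyl esters, the inter-unit ester and both exocyclic alkenes intact.

**Compound list**

1 | isobutyronitrile | CC(C)C#N | starting material
2 | 2-(3-chloropropyl)-2-methyl-1,3-dioxolane | CC1(CCCCl)OCCO1 | starting material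
3 | 2,2-dimethyl-5-(2-methyl-1,3-dioxolan-2-yl)pentanenitrile | CC1(CCCC(C)(C)C#N)OCCO1 | intermediate
4 | 2,2-dimethyl-5-(2-methyl-1,3-dioxolan-2-yl)pentanal | CC1(CCCC(C)(C)C=O)OCCO1 | intermediate
5 | 2,2-dimethyl-6-oxoheptanal | CC(=O)CCCC(C)(C)C=O | intermediate
6 | iodoform | IC(I)I | starting material
7 | (E)-8-iodo-6,6-dimethyloct-7-en-2-one | CC(=O)CCCC(C)(C)/C=C/I | intermediate
8 | triethyl phosphonoacetate | CCOC(=O)CP(=O)(OCC)OCC | starting material
9 | ethyl (2E,8E)-9-iodo-3,7,7-trimethylnona-2,8-dienoate | CCOC(=O)/C=C(\C)CCCC(C)(C)/C=C/I | intermediate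
10 | (E)-2-(3-chloroprop-1-en-1-yl)-4,4,5,5-tetramethyl-1,3,2-dioxaborolane | ClC/C=C/B1OC(C)(C)C(C)(C)O1 | starting material
11 | thiophenol | Sc1ccccc1 | starting material
12 | (E)-4,4,5,5-tetramethyl-2-[3-(phenylsulfanyl)prop-1-en-1-yl]-1,3,2-dioxaborolane | CC1(C)OB(/C=C/CSc2ccccc2)OC1(C)C | intermediate
13 | ethyl (2E,8E,10E)-3,7,7-trimethyl-12-(phenylsulfanyl)dodeca-2,8,10-trienoate | CCOC(=O)/C=C(\C)CCCC(C)(C)/C=C/C=C/CSc1ccccc1 | intermediate
14 | (2E,8E,10E)-3,7,7-trimethyl-12-(phenylsulfanyl)dodeca-2,8,10-trienoic acid | OC(=O)/C=C(\C)CCCC(C)(C)/C=C/C=C/CSc1ccccc1 | intermediate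
15 | (S)-4-benzyl-1,3-oxazolidin-2-one | O=C1N[C@@H](Cc2ccccc2)CO1 | starting material
16 | mixed anhydride of 14 with pivalic acid | CC(C)(C)C(=O)OC(=O)/C=C(\C)CCCC(C)(C)/C=C/C=C/CSc1ccccc1 | intermediate
17 | (S)-4-benzyl-3-[(2E,8E,10E)-3,7,7-trimethyl-12-(phenylsulfanyl)dodeca-2,8,10-trienoyl]-1,3-oxazolidin-2-one | O=C(/C=C(\C)CCCC(C)(C)/C=C/C=C/CSc1ccccc1)N1[C@@H](Cc2ccccc2)COC1=O | intermediate
18 | (4S)-4-benzyl-3-{[(1S,2S,4aS,8aS)-5,5,8a-trimethyl-2-[(phenylsulfanyl)methyl]-1,2,4a,5,6,7,8,8a-octahydronaphthalen-1-yl]carbonyl}-1,3-oxazolidin-2-one | c1ccccc1SC[C@H]1C=C[C@H]2C(C)(C)CCC[C@]2(C)[C@H]1C(=O)N1[C@@H](Cc2ccccc2)COC1=O | intermediate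
19 | {(1S,2S,4aS,8aS)-5,5,8a-trimethyl-2-[(phenylsulfanyl)methyl]-1,2,4a,5,6,7,8,8a-octahydronaphthalen-1-yl}methanol | c1ccccc1SC[C@H]1C=C[C@H]2C(C)(C)CCC[C@]2(C)[C@H]1CO | intermediate
20 | {(1S,2S,4aS,8aS)-5,5,8a-trimethyl-2-[(phenylsulfanyl)methyl]decahydronaphthalen-1-yl}methanol | c1ccccc1SC[C@H]1CC[C@H]2C(C)(C)CCC[C@]2(C)[C@H]1CO | intermediate
21 | {(1S,2S,4aS,8aS)-5,5,8a-trimethyl-2-[(phenylsulfinyl)methyl]decahydronaphthalen-1-yl}methanol (either configuration at sulfur) | O=S(C[C@H]1CC[C@H]2C(C)(C)CCC[C@]2(C)[C@H]1CO)c1ccccc1 | intermediate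
22 | albicanol, [(1S,4aS,8aS)-5,5,8a-trimethyl-2-methylidenedecahydronaphthalen-1-yl]methanol | C=C1CC[C@H]2C(C)(C)CCC[C@]2(C)[C@H]1CO | intermediate
23 | albicanal, (1S,4aS,8aS)-5,5,8a-trimethyl-2-methylidenedecahydronaphthalene-1-carbaldehyde | C=C1CC[C@H]2C(C)(C)CCC[C@]2(C)[C@H]1C=O | intermediate
24 | (R)-malic acid | O[C@H](CC(=O)O)C(=O)O | starting material
25 | (3R)-2,5-dioxooxolan-3-yl trifluoroacetate | FC(F)(F)C(=O)O[C@@H]1CC(=O)OC1=O | intermediate
26 | (3R)-3-hydroxy-4-methoxy-4-oxobutanoic acid | O[C@H](CC(=O)O)C(=O)OC | intermediate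
27 | 2-(trimethylsilyl)ethanol | C[Si](C)(C)CCO | starting material
28 | 1-methyl 4-[2-(trimethylsilyl)ethyl] (2R)-2-hydroxybutanedioate | O[C@H](CC(=O)OCC[Si](C)(C)C)C(=O)OC | intermediate
29 | allyl bromoacetate | C=CCOC(=O)CBr | starting material
30 | 1-methyl 3-(prop-2-en-1-yl) 2-[2-(trimethylsilyl)ethyl] (1R,2S)-1-hydroxypropane-1,2,3-tricarboxylate | O[C@@H](C(=O)OC)[C@H](CC(=O)OCC=C)C(=O)OCC[Si](C)(C)C | intermediate
31 | 1-methyl 4-(prop-2-en-1-yl) (2R)-2-hydroxybutanedioate | O[C@H](CC(=O)OCC=C)C(=O)OC | intermediate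
32 | 1-methyl 2,3-di(prop-2-en-1-yl) (1R,2S)-1-hydroxypropane-1,2,3-tricarboxylate | O[C@@H](C(=O)OC)[C@H](CC(=O)OCC=C)C(=O)OCC=C | intermediate
33 | O-trimethylsilyl ether of 30 | C[Si](C)(C)O[C@@H](C(=O)OC)[C@H](CC(=O)OCC=C)C(=O)OCC[Si](C)(C)C | intermediate
34 | 1-methyl 3-(prop-2-en-1-yl) 2-[2-(trimethylsilyl)ethyl] (1R,2S)-1-{[(1S,4aS,8aS)-5,5,8a-trimethyl-2-methylidenedecahydronaphthalen-1-yl]methoxy}propane-1,2,3-tricarboxylate | C=C1CC[C@H]2C(C)(C)CCC[C@]2(C)[C@H]1CO[C@@H](C(=O)OC)[C@H](CC(=O)OCC=C)C(=O)OCC[Si](C)(C)C | intermediate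
35 | 2-carboxylic acid of 34 (silylethyl ester removed) | C=C1CC[C@H]2C(C)(C)CCC[C@]2(C)[C@H]1CO[C@@H](C(=O)OC)[C@H](CC(=O)OCC=C)C(=O)O | intermediate
36 | (2E,6E)-farnesyl acetate | CC(=O)OC/C=C(\C)CC/C=C(\C)CCC=C(C)C | starting material
37 | (2E,6E,10E)-12-hydroxy-3,7,11-trimethyldodeca-2,6,10-trien-1-yl acetate | CC(=O)OC/C=C(\C)CC/C=C(\C)CC/C=C(\C)CO | intermediate
38 | (2E,6E)-9-[(2S,3S)-3-(hydroxymethyl)-3-methyloxiran-2-yl]-3,7-dimethylnona-2,6-dien-1-yl acetate | CC(=O)OC/C=C(\C)CC/C=C(\C)CC[C@@H]1O[C@@]1(C)CO | intermediate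
39 | tert-butyldiphenylsilyl ether of 38 | CC(=O)OC/C=C(\C)CC/C=C(\C)CC[C@@H]1O[C@@]1(C)CO[Si](c1ccccc1)(c1ccccc1)C(C)(C)C | intermediate
40 | {(1S,4aR,5R,6S,8aS)-5-{[tert-butyl(diphenyl)silyl]oxymethyl}-6-hydroxy-5,8a-dimethyl-2-methylidenedecahydronaphthalen-1-yl}methyl acetate | CC(C)(C)[Si](c1ccccc1)(c1ccccc1)OC[C@]1(C)[C@@H](O)CC[C@]2(C)[C@@H](COC(C)=O)C(=C)CC[C@@H]12 | intermediate
41 | C3 O-(imidazol-1-ylthiocarbonyl) derivative of 40 | CC(C)(C)[Si](c1ccccc1)(c1ccccc1)OC[C@]1(C)[C@@H](OC(=S)n3ccnc3)CC[C@]2(C)[C@@H](COC(C)=O)C(=C)CC[C@@H]12 | intermediate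
42 | {(1S,4aR,5R,8aS)-5-{[tert-butyl(diphenyl)silyl]oxymethyl}-5,8a-dimethyl-2-methylidenedecahydronaphthalen-1-yl}methyl acetate | CC(C)(C)[Si](c1ccccc1)(c1ccccc1)OC[C@]1(C)CCC[C@]2(C)[C@@H](COC(C)=O)C(=C)CC[C@@H]12 | intermediate
43 | {(1S,4aR,5R,8aS)-5-{[tert-butyl(diphenyl)silyl]oxymethyl}-5,8a-dimethyl-2-methylidenedecahydronaphthalen-1-yl}methanol | CC(C)(C)[Si](c1ccccc1)(c1ccccc1)OC[C@]1(C)CCC[C@]2(C)[C@@H](CO)C(=C)CC[C@@H]12 | intermediate
44 | (1S,4aR,5R,8aS)-5-{[tert-butyl(diphenyl)silyl]oxymethyl}-5,8a-dimethyl-2-methylidenedecahydronaphthalene-1-carbaldehyde | CC(C)(C)[Si](c1ccccc1)(c1ccccc1)OC[C@]1(C)CCC[C@]2(C)[C@@H](C=O)C(=C)CC[C@@H]12 | intermediate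
45 | O-trimethylsilyl ether of 32 | C[Si](C)(C)O[C@@H](C(=O)OC)[C@H](CC(=O)OCC=C)C(=O)OCC=C | intermediate
46 | 1-methyl 2,3-di(prop-2-en-1-yl) (1R,2S)-1-{[(1S,4aR,5R,8aS)-5-{[tert-butyl(diphenyl)silyl]oxymethyl}-5,8a-dimethyl-2-methylidenedecahydronaphthalen-1-yl]methoxy}propane-1,2,3-tricarboxylate | CC(C)(C)[Si](c1ccccc1)(c1ccccc1)OC[C@]1(C)CCC[C@]2(C)[C@@H](CO[C@@H](C(=O)OC)[C@H](CC(=O)OCC=C)C(=O)OCC=C)C(=C)CC[C@@H]12 | intermediate
47 | desilylated 46 (free C4α-CH2OH) | OC[C@]1(C)CCC[C@]2(C)[C@@H](CO[C@@H](C(=O)OC)[C@H](CC(=O)OCC=C)C(=O)OCC=C)C(=C)CC[C@@H]12 | intermediate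
48 | mixed anhydride of 35 with 2,4,6-trichlorobenzoic acid | C=C1CC[C@H]2C(C)(C)CCC[C@]2(C)[C@H]1CO[C@@H](C(=O)OC)[C@H](CC(=O)OCC=C)C(=O)OC(=O)c1c(Cl)cc(Cl)cc1Cl | intermediate
49 | tris-allyl ester of the target (ester of 35 with the C4α-CH2OH of 47) | C=C1CC[C@H]2C(C)(C)CCC[C@]2(C)[C@H]1CO[C@@H](C(=O)OC)[C@H](CC(=O)OCC=C)C(=O)OC[C@]1(C)CCC[C@]2(C)[C@@H](CO[C@@H](C(=O)OC)[C@H](CC(=O)OCC=C)C(=O)OCC=C)C(=C)CC[C@@H]12 | intermediate
50 | CNP0420141.2 (unit A albicanyl isocitrate ether, its C2' carboxyl esterified with the C4α-CH2OH of unit B; three free acids, two methyl esters) | C=C1CC[C@H]2C(C)(C)CCC[C@]2(C)[C@H]1CO[C@@H](C(=O)OC)[C@H](CC(=O)O)C(=O)OC[C@]1(C)CCC[C@]2(C)[C@@H](CO[C@@H](C(=O)OC)[C@H](CC(=O)O)C(=O)O)C(=C)CC[C@@H]12 | target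

**Step count and risks**

Total step count: 32. Longest linear sequence: 16 steps (1–4, 6–13, 19, 20, 31, 32).

Steps most likely to fail:

Step 9 (cycloaddition). The bulky chelated imide may not reach the crowded transition state in which C5–C10 forms between a quaternary-to-be carbon and a neopentyl diene terminus. The result would be no reaction, reaction through a non-chelated conformer with loss of facial control, or competing exo addition (cis ring fusion). The fallback sets out from 13 and returns at 19. It replaces auxiliary control by catalyst control on a smaller activating group. Ester 13 is reduced with iBu2AlH (CH2Cl2, −78 °C) to (2E,8E,10E)-3,7,7-trimethyl-12-(phenylsulfanyl)dodeca-2,8,10-trien-1-ol F1. Oxidation with MnO2 (CH2Cl2, rt) gives (2E,8E,10E)-3,7,7-trimethyl-12-(phenylsulfanyl)dodeca-2,8,10-trienal F2. An intramolecular Diels–Alder reaction of this trienal, catalysed by a chiral oxazaborolidinium triflimide whose enantiomer is chosen for the Si face of C9 (CH2Cl2, −78 → −40 °C), should give (1S,2S,4aS,8aS)-5,5,8a-trimethyl-2-[(phenylsulfanyl)methyl]-1,2,4a,5,6,7,8,8a-octahydronaphthalene-1-carbaldehyde F3. NaBH4 (MeOH, 0 °C) then gives 19.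

Step 19 (reductive etherification; step 29 runs the same hazard). The Lewis acid may shift the exocyclic double bond into conjugation or epimerise C9 through enol-ether formation from the oxocarbenium ion before hydride transfer. Capture of the hindered aldehyde by the weakly nucleophilic silyl ether may also be too slow, leaving simple reduction to the alcohol. The fallback sets out from 22 and returns at 34, and avoids the aldehyde. Albicanol 22 is converted with (CF3SO2)2O and 2,6-lutidine (CH2Cl2, −78 °C) into albicanyl trifluoromethanesulfonate F4. This alkylates the hydroxyl of 30 in the presence of 2,6-di-tert-butyl-4-methylpyridine (CH2Cl2, 0 °C → rt; SN2 O-alkylation under non-basic conditions) to give 34.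

Step 31 (esterification). Activation of the acid may cause β-elimination of the drimanyl alkoxide or epimerisation at C2', and acylation of the neopentyl alcohol may be slow. The fallback sets out from 30 and 47 and returns at 49. It forms the ester before the ether, so the activated acid carries no drimane unit and can be used in excess. Bu4NF (THF, 0 °C) removes the silylethyl ester of 30 to give (2S,3R)-3-hydroxy-4-methoxy-4-oxo-2-[2-oxo-2-(prop-2-en-1-yloxy)ethyl]butanoic acid F5. Carbodiimide coupling with 47 (iPrN=C=NiPr, DMAP cat., CH2Cl2, 0 °C) gives the hydroxy ester of F5 with the C4α-CH2OH of 47 F6. Silylation as in step 19 gives the trimethylsilyl ether of that hydroxy ester F7, and reductive etherification with aldehyde 23 (Et3SiH, Me3SiOTf, CH2Cl2, −78 → −40 °C) gives 49.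

**Further compounds**

F1 | step 9 | (2E,8E,10E)-3,7,7-trimethyl-12-(phenylsulfanyl)dodeca-2,8,10-trien-1-ol | OC/C=C(\C)CCCC(C)(C)/C=C/C=C/CSc1ccccc1
F2 | step 9 | (2E,8E,10E)-3,7,7-trimethyl-12-(phenylsulfanyl)dodeca-2,8,10-trienal | O=C/C=C(\C)CCCC(C)(C)/C=C/C=C/CSc1ccccc1
F3 | step 9 | (1S,2S,4aS,8aS)-5,5,8a-trimethyl-2-[(phenylsulfanyl)methyl]-1,2,4a,5,6,7,8,8a-octahydronaphthalene-1-carbaldehyde | c1ccccc1SC[C@H]1C=C[C@H]2C(C)(C)CCC[C@]2(C)[C@H]1C=O
F4 | step 19 | albicanyl trifluoromethanesulfonate | C=C1CC[C@H]2C(C)(C)CCC[C@]2(C)[C@H]1COS(=O)(=O)C(F)(F)F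
F5 | step 31 | (2S,3R)-3-hydroxy-4-methoxy-4-oxo-2-[2-oxo-2-(prop-2-en-1-yloxy)ethyl]butanoic acid | O[C@@H](C(=O)OC)[C@H](CC(=O)OCC=C)C(=O)O
F6 | step 31 | ester of F5 with the C4α-CH2OH of 47 (free C1' hydroxyl) | O[C@@H](C(=O)OC)[C@H](CC(=O)OCC=C)C(=O)OC[C@]1(C)CCC[C@]2(C)[C@@H](CO[C@@H](C(=O)OC)[C@H](CC(=O)OCC=C)C(=O)OCC=C)C(=C)CC[C@@H]12
F7 | step 31 | O-trimethylsilyl ether of F6 | C[Si](C)(C)O[C@@H](C(=O)OC)[C@H](CC(=O)OCC=C)C(=O)OC[C@]1(C)CCC[C@]2(C)[C@@H](CO[C@@H](C(=O)OC)[C@H](CC(=O)OCC=C)C(=O)OCC=C)C(=C)CC[C@@H]12
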